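The ten-membered carbocycle is closed last, at C7–C8 (germacrane numbering), by an intramolecular chromium-mediated allylation. The precursor is a 3-(bromomethyl)butenolide that already carries the lactone, the 4,5-epoxide and the cis,cis-dienoate chain ending in the C8 aldehyde. In one operation the γ-carbon C7 attacks C8, the ring closes, the butenolide becomes the α-methylene lactone (C11=C13) and C7 is set from C6. The step exploits the homoallylic alcohol unit C13=C11–C7–C8–O formed by the lactone ring and the ten-membered ring. C9 comes from (S)-malate, C6 from catalytic vinylation, C4/C5 from directed epoxidation; C8 is corrected by oxidation–reduction before acylation.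

Key step: step 15

Remark: atoms carry germacrane numbers (ring C1–C10; C4 bears methyl C15, C10 bears ester carbon C14; lactone C11–C13 closed on O6). Compounds 1, 5, 11 and 17 are taken as commercial.

Step 1
Reactants: 1 (E)-2-methylbut-2-en-1-ol
Product: 2 [(2S,3S)-2,3-dimethyloxiran-2-yl]methanol
Conditions: Ti(OiPr)4 (10 mol %), L-(+)-diethyl tartrate (12 mol %), t-BuOOH, 4 Å MS, CH2Cl2, −20 °C
Reagents that add atoms: tert-butyl hydroperoxide, CC(C)(C)OO
Why: Sharpless asymmetric epoxidation of a primary allylic alcohol; the L-(+)-tartrate titanium complex should deliver oxygen to the face that gives the (2S,3S) epoxide, the same sense as for geraniol.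

Step 2
Reactants: 2 [(2S,3S)-2,3-dimethyloxiran-2-yl]methanol
Product: 4 (2R,3S)-2,3-dimethyloxirane-2-carboxylic acid, via epoxy aldehyde 3 (not isolated)
Conditions: RuCl3·xH2O (2 mol %), NaIO4, EtOAc/MeCN/H2O, 0 °C → rt
Reagents that add atoms: sodium periodate, [Na+].[O-]I(=O)(=O)=O; water, O
Why: Ruthenium tetroxide oxidation (catalytic RuCl3 with periodate) should take the primary alcohol through the aldehyde hydrate to the acid without touching the epoxide centres (the C2 descriptor changes only through CIP priority).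

Step 3
Reactants: 5 dimethyl (S)-malate
Product: 6 methyl (S)-3,4-dihydroxybutanoate
Conditions: BH3·SMe2, NaBH4 (5 mol %), THF, 0 °C → rt; MeOH
Reagents that add atoms: none
Why: Hydroxyl-directed borane reduction of an α-hydroxy ester through a cyclic alkoxyborane should reduce only the ester next to the hydroxyl and leave the stereocentre intact.

Step 4
Reactants: 6 methyl (S)-3,4-dihydroxybutanoate
Product: 7 methyl (S)-3,4-bis(triethylsilyloxy)butanoate
Conditions: Et3SiCl, imidazole, DMF, 0 °C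
Reagents that add atoms: chlorotriethylsilane, CC[Si](CC)(CC)Cl
Why: Standard silylation of both hydroxyls; the primary triethylsilyl ether is the group that step 14 later turns into the aldehyde.

Step 5
Reactants: 7 methyl (S)-3,4-bis(triethylsilyloxy)butanoate
Product: 9 methyl (3S)-2-formyl-3,4-bis(triethylsilyloxy)butanoate (formyl/enol tautomers, C2 not defined), via lithium enolate 8 (not isolated)
Conditions: LDA, THF, −78 °C; HCO2Me, −78 → −20 °C; AcOH
Reagents that add atoms: methyl formate, COC=O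
Why: Crossed Claisen condensation of the ester lithium enolate with methyl formate; β-elimination of the silyloxy group should be slow at −78 °C and the C2 centre disappears in the next step.

Step 6
Reactants: 9 methyl (3S)-2-formyl-3,4-bis(triethylsilyloxy)butanoate
Product: 10 methyl (2E,3S)-2-[(tosyloxy)methylidene]-3,4-bis(triethylsilyloxy)butanoate
Conditions: TsCl, N-methylimidazole, Et3N, MeCN, −15 °C
Reagents that add atoms: p-toluenesulfonyl chloride, Cc1ccc(cc1)S(Cl)(=O)=O
Why: Enol tosylation of an α-formyl ester under non-chelating amine conditions, which is known to give the (E)-tosylate with the sulfonyloxy group trans to the ester; this fixes the C10=C1 geometry.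

Step 7
Reactants: 10 methyl (2E,3S)-2-[(tosyloxy)methylidene]-3,4-bis(triethylsilyloxy)butanoate, 11 (E)-3-methylpent-2-en-4-yn-1-ol
Product: 12 methyl (2E,6E)-2-[(1S)-1,2-bis(triethylsilyloxy)ethyl]-8-hydroxy-6-methylocta-2,6-dien-4-ynoate
Conditions: PdCl2(PPh3)2 (5 mol %), CuI (10 mol %), i-Pr2NEt, DMF, 50 °C
Reagents that add atoms: none
Why: Sonogashira coupling of an activated enol tosylate with a terminal alkyne should proceed with retention of the alkene geometry and tolerates the free allylic alcohol.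

Step 8
Reactants: 12 methyl (2E,6E)-2-[(1S)-1,2-bis(triethylsilyloxy)ethyl]-8-hydroxy-6-methylocta-2,6-dien-4-ynoate
Product: 13 methyl (2E,6E)-2-[(1S)-1,2-bis(triethylsilyloxy)ethyl]-6-methyl-8-oxoocta-2,6-dien-4-ynoate
Conditions: MnO2, CH2Cl2, rt
Reagents that add atoms: none
Why: MnO2 oxidation is selective for the allylic alcohol and should give the enal without touching silyl ethers or esters.

Step 9
Reactants: 13 methyl (2E,6E)-2-[(1S)-1,2-bis(triethylsilyloxy)ethyl]-6-methyl-8-oxoocta-2,6-dien-4-ynoate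
Product: 14 methyl (2E,6E,8S)-2-[(1S)-1,2-bis(triethylsilyloxy)ethyl]-8-hydroxy-6-methyldeca-2,6,9-trien-4-ynoate
Conditions: Zn(CH=CH2)2, (−)-DAIB (10 mol %), toluene, −20 °C; aq NH4Cl
Reagents that add atoms: divinylzinc, C=C[Zn]C=C
Why: Amino alcohol-catalysed addition of an alkenylzinc reagent to an aldehyde; the (−)-DAIB zinc complex should deliver the vinyl group to the Si face, which gives the 6S carbinol (C8 of this chain).

Step 10
Reactants: 14 methyl (2E,6E,8S)-2-[(1S)-1,2-bis(triethylsilyloxy)ethyl]-8-hydroxy-6-methyldeca-2,6,9-trien-4-ynoate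
Product: 15 methyl (2E)-2-[(1S)-1,2-bis(triethylsilyloxy)ethyl]-5-{(2R,3R)-3-[(1S)-1-hydroxyprop-2-en-1-yl]-2-methyloxiran-2-yl}pent-2-en-4-ynoate
Conditions: m-CPBA, Na2HPO4, CH2Cl2, 0 °C
Reagents that add atoms: 3-chloroperbenzoic acid, OOC(=O)c1cccc(Cl)c1
Why: Hydroxyl-directed peracid epoxidation; the methyl group cis to C6 imposes 1,3-allylic strain, so the hydrogen-bonded peracid should attack the face that gives the threo epoxy alcohol (4R,5R), and the trisubstituted alkene should react before the vinyl group.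

Step 11
Reactants: 15 methyl (2E)-2-[(1S)-1,2-bis(triethylsilyloxy)ethyl]-5-{(2R,3R)-3-[(1S)-1-hydroxyprop-2-en-1-yl]-2-methyloxiran-2-yl}pent-2-en-4-ynoate
Product: 16 methyl (2E,4Z)-2-[(1S)-1,2-bis(triethylsilyloxy)ethyl]-5-{(2R,3R)-3-[(1S)-1-hydroxyprop-2-en-1-yl]-2-methyloxiran-2-yl}penta-2,4-dienoate
Conditions: H2 (1 atm), Pd/CaCO3 poisoned with Pb(OAc)2 (Lindlar catalyst), quinoline, EtOAc, rt
Reagents that add atoms: none
Why: Lindlar semi-hydrogenation adds hydrogen syn to the alkyne and should give the Z alkene C2=C3, while the poisoned catalyst leaves the alkenes and the epoxide alone.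

Step 12
Reactants: 16 methyl (2E,4Z)-2-[(1S)-1,2-bis(triethylsilyloxy)ethyl]-5-{(2R,3R)-3-[(1S)-1-hydroxyprop-2-en-1-yl]-2-methyloxiran-2-yl}penta-2,4-dienoate, 17 2-(bromomethyl)acrylic acid
Product: 19 2-(bromomethyl)acrylate ester of 16 at its secondary hydroxyl (O6), via O-acylisourea 18 (not isolated)
Conditions: DIC, DMAP (5 mol %), CH2Cl2, −20 → 0 °C
Reagents that add atoms: none
Why: Carbodiimide (Steglich) esterification acylates the secondary alcohol with retention at C6; low temperature and little DMAP should keep the allylic bromide intact.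

Step 13
Reactants: 19 2-(bromomethyl)acrylate ester of 16
Product: 20 methyl (2E,4Z)-2-[(1S)-1,2-bis(triethylsilyloxy)ethyl]-5-{(2R,3R)-3-[(2S)-4-(bromomethyl)-5-oxo-2,5-dihydrofuran-2-yl]-2-methyloxiran-2-yl}penta-2,4-dienoate
Conditions: second-generation Grubbs catalyst RuCl2(=CHPh)(PCy3)(H2IMes) (5 mol %), CH2Cl2, 40 °C, 10 mM
Reagents that add atoms: none
Why: Ring-closing metathesis of the vinyl group with the acrylate should give the butenolide; closure onto C2=C3 instead would need a trans-fused epoxide in a five-membered ring and is not possible.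

Step 14
Reactants: 20 butenolide bromide (name as in step 13)
Product: 22 methyl (2E,4Z)-5-{(2R,3R)-3-[(2S)-4-(bromomethyl)-5-oxo-2,5-dihydrofuran-2-yl]-2-methyloxiran-2-yl}-2-[(1S)-2-oxo-1-(triethylsilyloxy)ethyl]penta-2,4-dienoate, via alkoxysulfonium chloride 21 (not isolated)
Conditions: (COCl)2, DMSO, CH2Cl2, −78 → −45 °C; i-Pr2NEt, −78 → −20 °C
Reagents that add atoms: none
Why: Swern oxidation converts a primary triethylsilyl ether directly into the aldehyde through the alkoxysulfonium salt (oxidative desilylation) while the secondary silyl ether should survive; the hindered amine avoids alkylation by the allylic bromide.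

Step 15
Reactants: 22 aldehyde bromide (name as in step 14)
Product: 24 methyl (1(10)E,2Z,4R,5R,6S,7R,8R,9S)-4,5-epoxy-8-hydroxy-9-(triethylsilyloxy)germacra-1(10),2,11(13)-trien-12,6-olid-14-oate, via allylchromium dichloride 23 (not isolated)
Conditions: CrCl2 (8 equiv), THF, 4 Å MS, 25 °C, syringe-pump addition, 2 mM
Reagents that add atoms: none
Why: Divalent chromium reduces the allylic bromide in two one-electron steps to a σ-allyl complex of trivalent chromium (23), whose γ-carbon C7 adds to the tethered aldehyde carbon C8 through a six-membered chair transition state while the double bond moves to C11=C13 (intramolecular Nozaki–Hiyama–Kishi allylation). The closest known reactions are the CrCl2-mediated additions of 3-(bromomethyl)furan-2(5H)-ones to aldehydes and the CrCl2 ring closures of (bromomethyl)acrylate aldehydes to ten-membered germacranolides. The carbocycle closes in a 10-exo-trig mode by the C7–C8 bond. C7 is controlled by C6, because the new bond should form on the butenolide face opposite to the C5 substituent and so give the trans-fused lactone (7R); C8 is controlled by the chair with the ring-locked allyl geometry and C9 equatorial, reinforced by Felkin–Anh control from the 9-silyloxy group, which predicts the 8R carbinol that steps 16 and 17 invert. The step needs γ-attack (inherent to allylchromium reagents), ring closure faster than oligomerisation (high dilution; the cis,cis-diene and the trans-epoxide fold the chain) and inertness of epoxide, esters and the epimerisable C9 (neutral aprotic medium, the organochromium adds only to the aldehyde).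

Step 16
Reactants: 24 (8R)-alcohol (name as in step 15)
Product: 25 methyl (1(10)E,2Z,4R,5R,6S,7S,9S)-4,5-epoxy-8-oxo-9-(triethylsilyloxy)germacra-1(10),2,11(13)-trien-12,6-olid-14-oate (7S only through CIP priority; geometry unchanged)
Conditions: Dess–Martin periodinane, NaHCO3, CH2Cl2, 0 °C
Reagents that add atoms: none
Why: Dess–Martin oxidation under buffered conditions should give the β,γ-unsaturated ketone without moving the exocyclic alkene into conjugation; it erases the C8 centre.

Step 17
Reactants: 25 ketone (name as in step 16)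
Product: 26 methyl (1(10)E,2Z,4R,5R,6S,7R,8S,9S)-4,5-epoxy-8-hydroxy-9-(triethylsilyloxy)germacra-1(10),2,11(13)-trien-12,6-olid-14-oate
Conditions: NaBH4, CeCl3·7H2O, MeOH, −78 °C
Reagents that add atoms: none
Why: Luche reduction is 1,2-selective and spares the α-methylene lactone; hydride should attack the outer face of the ring ketone, anti to C6 and in the Felkin–Anh sense with respect to the 9-silyloxy group, which gives the 8S alcohol syn to O9.

Step 18
Reactants: 26 (8S)-alcohol (name as in step 17), 4 (2R,3S)-2,3-dimethyloxirane-2-carboxylic acid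
Product: 28 methyl (1(10)E,2Z,4R,5R,6S,7S,8S,9S)-8-{[(2R,3S)-2,3-dimethyloxirane-2-carbonyl]oxy}-4,5-epoxy-9-(triethylsilyloxy)germacra-1(10),2,11(13)-trien-12,6-olid-14-oate (7S only through CIP priority of silicon), via mixed anhydride 27 (not isolated)
Conditions: 4, 2,4,6-Cl3C6H2COCl, Et3N, toluene, rt; then 26, DMAP, rt
Reagents that add atoms: none
Why: Yamaguchi esterification through the mixed anhydride should acylate the hindered 8-hydroxyl with retention at C8 and without opening the epoxy acid.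

Step 19
Reactants: 28 8-ester 9-silyl ether (name as in step 18)
Product: 29 methyl (1(10)E,2Z,4R,5R,6S,7R,8S,9S)-8-{[(2R,3S)-2,3-dimethyloxirane-2-carbonyl]oxy}-4,5-epoxy-9-hydroxygermacra-1(10),2,11(13)-trien-12,6-olid-14-oate
Conditions: HF·pyridine, pyridine (excess), THF, 0 °C
Reagents that add atoms: none
Why: Buffered fluoride cleavage of the secondary silyl ether; epoxides and esters should be stable to HF·pyridine in excess pyridine.

Step 20
Reactants: 29 9-alcohol (name as in step 19)
Product: 30 methyl (1(10)E,2Z,4R,5R,6S,7R,8S,9S)-9-acetoxy-8-{[(2R,3S)-2,3-dimethyloxirane-2-carbonyl]oxy}-4,5-epoxygermacra-1(10),2,11(13)-trien-12,6-olid-14-oate (CNP0229507.5)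
Conditions: Ac2O, pyridine, DMAP (cat.), CH2Cl2, 0 °C
Reagents that add atoms: acetic anhydride, CC(=O)OC(C)=O
Why: DMAP-catalysed acetylation of the free 9-hydroxyl should complete the target without acyl migration.

Compound list

1 | (E)-2-methylbut-2-en-1-ol | C/C=C(\C)CO | starting material
2 | [(2S,3S)-2,3-dimethyloxiran-2-yl]methanol | OC[C@]1(C)O[C@H]1C | intermediate
3 | (2R,3S)-2,3-dimethyloxirane-2-carbaldehyde | O=C[C@]1(C)O[C@H]1C | intermediate
4 | (2R,3S)-2,3-dimethyloxirane-2-carboxylic acid | OC(=O)[C@]1(C)O[C@H]1C | intermediate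
5 | dimethyl (S)-malate | COC(=O)C[C@H](O)C(=O)OC | starting material
6 | methyl (S)-3,4-dihydroxybutanoate | COC(=O)C[C@H](O)CO | intermediate
7 | methyl (S)-3,4-bis(triethylsilyloxy)butanoate | CC[Si](CC)(CC)OC[C@@H](O[Si](CC)(CC)CC)CC(=O)OC | intermediate
8 | lithium enolate of 7 | CC[Si](CC)(CC)OC[C@@H](O[Si](CC)(CC)CC)C=C(OC)O[Li] | intermediate
9 | methyl (3S)-2-formyl-3,4-bis(triethylsilyloxy)butanoate | CC[Si](CC)(CC)OC[C@@H](O[Si](CC)(CC)CC)C(C=O)C(=O)OC | intermediate
10 | methyl (2E,3S)-2-[(tosyloxy)methylidene]-3,4-bis(triethylsilyloxy)butanoate | CC[Si](CC)(CC)OC[C@@H](O[Si](CC)(CC)CC)/C(C(=O)OC)=C\OS(=O)(=O)c1ccc(C)cc1 | intermediate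
11 | (E)-3-methylpent-2-en-4-yn-1-ol | C#C/C(C)=C/CO | starting material
12 | methyl (2E,6E)-2-[(1S)-1,2-bis(triethylsilyloxy)ethyl]-8-hydroxy-6-methylocta-2,6-dien-4-ynoate | CC[Si](CC)(CC)OC[C@@H](O[Si](CC)(CC)CC)/C(C(=O)OC)=C\C#C/C(C)=C/CO | intermediate
13 | methyl (2E,6E)-2-[(1S)-1,2-bis(triethylsilyloxy)ethyl]-6-methyl-8-oxoocta-2,6-dien-4-ynoate | CC[Si](CC)(CC)OC[C@@H](O[Si](CC)(CC)CC)/C(C(=O)OC)=C\C#C/C(C)=C/C=O | intermediate
14 | methyl (2E,6E,8S)-2-[(1S)-1,2-bis(triethylsilyloxy)ethyl]-8-hydroxy-6-methyldeca-2,6,9-trien-4-ynoate | CC[Si](CC)(CC)OC[C@@H](O[Si](CC)(CC)CC)/C(C(=O)OC)=C\C#C/C(C)=C/[C@@H](O)C=C | intermediate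
15 | methyl (2E)-2-[(1S)-1,2-bis(triethylsilyloxy)ethyl]-5-{(2R,3R)-3-[(1S)-1-hydroxyprop-2-en-1-yl]-2-methyloxiran-2-yl}pent-2-en-4-ynoate | CC[Si](CC)(CC)OC[C@@H](O[Si](CC)(CC)CC)/C(C(=O)OC)=C\C#C[C@@]1(C)O[C@@H]1[C@@H](O)C=C | intermediate
16 | methyl (2E,4Z)-2-[(1S)-1,2-bis(triethylsilyloxy)ethyl]-5-{(2R,3R)-3-[(1S)-1-hydroxyprop-2-en-1-yl]-2-methyloxiran-2-yl}penta-2,4-dienoate | CC[Si](CC)(CC)OC[C@@H](O[Si](CC)(CC)CC)/C(C(=O)OC)=C\C=C/[C@@]1(C)O[C@@H]1[C@@H](O)C=C | intermediate
17 | 2-(bromomethyl)acrylic acid | C=C(CBr)C(=O)O | starting material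
18 | O-acylisourea of 17 with N,N'-diisopropylcarbodiimide | C=C(CBr)C(=O)OC(=NC(C)C)NC(C)C | intermediate
19 | 2-(bromomethyl)acrylate ester of 16 at O6 | CC[Si](CC)(CC)OC[C@@H](O[Si](CC)(CC)CC)/C(C(=O)OC)=C\C=C/[C@@]1(C)O[C@@H]1[C@@H](OC(=O)C(=C)CBr)C=C | intermediate
20 | methyl (2E,4Z)-2-[(1S)-1,2-bis(triethylsilyloxy)ethyl]-5-{(2R,3R)-3-[(2S)-4-(bromomethyl)-5-oxo-2,5-dihydrofuran-2-yl]-2-methyloxiran-2-yl}penta-2,4-dienoate | CC[Si](CC)(CC)OC[C@@H](O[Si](CC)(CC)CC)/C(C(=O)OC)=C\C=C/[C@@]1(C)O[C@@H]1[C@H]1OC(=O)C(CBr)=C1 | intermediate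
21 | dimethyl(alkoxy)sulfonium chloride at O8 of 20 (primary silyl group replaced) | C[S+](C)OC[C@@H](O[Si](CC)(CC)CC)/C(C(=O)OC)=C\C=C/[C@@]1(C)O[C@@H]1[C@H]1OC(=O)C(CBr)=C1.[Cl-] | intermediate
22 | methyl (2E,4Z)-5-{(2R,3R)-3-[(2S)-4-(bromomethyl)-5-oxo-2,5-dihydrofuran-2-yl]-2-methyloxiran-2-yl}-2-[(1S)-2-oxo-1-(triethylsilyloxy)ethyl]penta-2,4-dienoate | O=C[C@@H](O[Si](CC)(CC)CC)/C(C(=O)OC)=C\C=C/[C@@]1(C)O[C@@H]1[C@H]1OC(=O)C(CBr)=C1 | intermediate
23 | allylchromium dichloride from 22 (CrCl2 on C13 in place of Br, trivalent chromium) | O=C[C@@H](O[Si](CC)(CC)CC)/C(C(=O)OC)=C\C=C/[C@@]1(C)O[C@@H]1[C@H]1OC(=O)C(C[Cr](Cl)Cl)=C1 | intermediate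
24 | methyl (1(10)E,2Z,4R,5R,6S,7R,8R,9S)-4,5-epoxy-8-hydroxy-9-(triethylsilyloxy)germacra-1(10),2,11(13)-trien-12,6-olid-14-oate | C=C1C(=O)O[C@H]2[C@H]1[C@@H](O)[C@@H](O[Si](CC)(CC)CC)/C(C(=O)OC)=C\C=C/[C@@]1(C)O[C@H]21 | intermediate
25 | methyl (1(10)E,2Z,4R,5R,6S,7S,9S)-4,5-epoxy-8-oxo-9-(triethylsilyloxy)germacra-1(10),2,11(13)-trien-12,6-olid-14-oate | C=C1C(=O)O[C@H]2[C@H]1C(=O)[C@@H](O[Si](CC)(CC)CC)/C(C(=O)OC)=C\C=C/[C@@]1(C)O[C@H]21 | intermediate
26 | methyl (1(10)E,2Z,4R,5R,6S,7R,8S,9S)-4,5-epoxy-8-hydroxy-9-(triethylsilyloxy)germacra-1(10),2,11(13)-trien-12,6-olid-14-oate | C=C1C(=O)O[C@H]2[C@H]1[C@H](O)[C@@H](O[Si](CC)(CC)CC)/C(C(=O)OC)=C\C=C/[C@@]1(C)O[C@H]21 | intermediate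
27 | mixed anhydride of 4 with 2,4,6-trichlorobenzoic acid | Clc1cc(Cl)c(C(=O)OC(=O)[C@]2(C)O[C@H]2C)c(Cl)c1 | intermediate
28 | methyl (1(10)E,2Z,4R,5R,6S,7S,8S,9S)-8-{[(2R,3S)-2,3-dimethyloxirane-2-carbonyl]oxy}-4,5-epoxy-9-(triethylsilyloxy)germacra-1(10),2,11(13)-trien-12,6-olid-14-oate | C=C1C(=O)O[C@H]2[C@H]1[C@H](OC(=O)[C@]1(C)O[C@H]1C)[C@@H](O[Si](CC)(CC)CC)/C(C(=O)OC)=C\C=C/[C@@]1(C)O[C@H]21 | intermediate
29 | methyl (1(10)E,2Z,4R,5R,6S,7R,8S,9S)-8-{[(2R,3S)-2,3-dimethyloxirane-2-carbonyl]oxy}-4,5-epoxy-9-hydroxygermacra-1(10),2,11(13)-trien-12,6-olid-14-oate | C=C1C(=O)O[C@H]2[C@H]1[C@H](OC(=O)[C@]1(C)O[C@H]1C)[C@@H](O)/C(C(=O)OC)=C\C=C/[C@@]1(C)O[C@H]21 | intermediate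
30 | methyl (1(10)E,2Z,4R,5R,6S,7R,8S,9S)-9-acetoxy-8-{[(2R,3S)-2,3-dimethyloxirane-2-carbonyl]oxy}-4,5-epoxygermacra-1(10),2,11(13)-trien-12,6-olid-14-oate (CNP0229507.5) | C=C1C(=O)O[C@H]2[C@H]1[C@H](OC(=O)[C@]1(C)O[C@H]1C)[C@@H](OC(C)=O)/C(C(=O)OC)=C\C=C/[C@@]1(C)O[C@H]21 | target

Total step count: 20. Longest linear sequence: 18 steps (steps 3–20, from dimethyl (S)-malate); steps 1–2 make acid 4 for step 18.

Steps most likely to fail

1. Step 15 (ring closure). The allylchromium may be protonated or may add to a second molecule faster than the ten-membered ring closes, or the chain may close on the same face as C5 and give the cis-fused lactone. Fallback: the transient organochromium is replaced by an isolable allylboron nucleophile. It sets out from acrylate 19: CuCl-catalysed borylation with bis(pinacolato)diboron and KOAc (known for 2-(halomethyl)acrylates) should give the 2-(pinacolborylmethyl)acrylate ester F1. Ring-closing metathesis as in step 13 should give the butenolide allylboronate F2, and Swern oxidative desilylation as in step 14 the aldehyde allylboronate F3. Heating F3 in dilute toluene should close the ring by intramolecular allylboration (the known aldehyde addition of 2-alkoxycarbonyl allylboronates, same chair and same C7/C8 outcome), and mild hydrolysis of the borate comes back to 24.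

2. Step 17 (C8 by reduction). Hydride delivery may be poorly face-selective, or the ketone may enolise towards C7 and pull the exocyclic alkene into the ring. Fallback: the ketone stage is avoided. It sets out from the 8R alcohol 24, which is inverted in the esterification itself by a Mitsunobu reaction with acid 4 (PPh3, DIAD, toluene, 0 °C → rt), and comes back at 28; this fallback makes no new compound (F0).

3. Step 10 (directed epoxidation). The peracid may also epoxidise the vinyl group, or the threo preference may be eroded by the conjugated enyne. Fallback: the epoxide is set by reagent control before C6 exists. It sets out from primary allylic alcohol 12: Sharpless epoxidation with Ti(OiPr)4, D-(−)-diethyl tartrate and t-BuOOH should give the epoxy alcohol F4, and Dess–Martin oxidation the epoxy aldehyde F5. Divinylzinc addition with (−)-DAIB as in step 9 (catalyst control against the Felkin preference of the epoxy aldehyde) comes back to 15.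

Further compounds

F1 | step 15 | 2-(pinacolborylmethyl)acrylate ester of 16 at O6 (19 with the boronate in place of Br) | CC[Si](CC)(CC)OC[C@@H](O[Si](CC)(CC)CC)/C(C(=O)OC)=C\C=C/[C@@]1(C)O[C@@H]1[C@@H](OC(=O)C(=C)CB1OC(C)(C)C(C)(C)O1)C=C
F2 | step 15 | butenolide allylboronate (20 with the boronate in place of Br) | CC[Si](CC)(CC)OC[C@@H](O[Si](CC)(CC)CC)/C(C(=O)OC)=C\C=C/[C@@]1(C)O[C@@H]1[C@H]1OC(=O)C(CB2OC(C)(C)C(C)(C)O2)=C1
F3 | step 15 | aldehyde allylboronate (22 with the boronate in place of Br) | O=C[C@@H](O[Si](CC)(CC)CC)/C(C(=O)OC)=C\C=C/[C@@]1(C)O[C@@H]1[C@H]1OC(=O)C(CB2OC(C)(C)C(C)(C)O2)=C1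
F0 | step 17 | none | none
F4 | step 10 | methyl (2E)-2-[(1S)-1,2-bis(triethylsilyloxy)ethyl]-5-[(2R,3R)-3-(hydroxymethyl)-2-methyloxiran-2-yl]pent-2-en-4-ynoate | CC[Si](CC)(CC)OC[C@@H](O[Si](CC)(CC)CC)/C(C(=O)OC)=C\C#C[C@@]1(C)O[C@@H]1CO
F5 | step 10 | methyl (2E)-2-[(1S)-1,2-bis(triethylsilyloxy)ethyl]-5-[(2R,3S)-3-formyl-2-methyloxiran-2-yl]pent-2-en-4-ynoate | CC[Si](CC)(CC)OC[C@@H](O[Si](CC)(CC)CC)/C(C(=O)OC)=C\C#C[C@@]1(C)O[C@@H]1C=O
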